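## Structural features

The target is a 2,3-dihydrobenzofuran in which benzene ring A (C3a to C7a) is fused to the oxygen heterocycle ring B (O1, C2, C3). Ring A carries an acetyl group at C5 and a hydroxyl at C6 that is hydrogen-bonded to it; C4 and C7 are unsubstituted. The only stereocentres are the neighbouring C2 and C3 of ring B, both R, with the C2 side chain and the C3 oxygen on the same face (cis). C2 bears a 3-acetoxyprop-1-en-2-yl group (C1' is the alkene carbon bonded to C2), and C3 bears an angelate, a (Z)-2-methylbut-2-enoate. The fragile points are the angelate (drift to the E ester with nucleophilic catalysts, acid or heat), the benzylic C3 ester (ionisation or elimination across C2–C3 would aromatise ring B to a benzofuran and erase both stereocentres) and the allylic acetate. The real difficulty is to set the contiguous cis C2/C3 pair in the absolute sense, to carry it through without ever ionising C3, and to tell three oxygen functions apart (primary allylic, secondary benzylic, phenolic). The feature the plan exploits is that O1 is bonded to C7a and C7a is para to the C5 acetyl group: the O1–C7a bond can therefore be made by addition–elimination of an alkoxide on a fluoroarene, closing ring B without touching C2 or C3.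

## Logic of the disconnections

20 to 19. The bond cut is the O–CH2 bond of a benzyl-type ether on the C6 oxygen (a protecting-group bond, no skeletal change). The phenol has to stay masked until all base and acylation chemistry is over, because as a phenoxide it would cancel the activation used in the ring closure and would compete in both acylations. The gain is that 19 has a single function left to unmask. The demand is an unmasking that is neither acidic nor basic, since acid ionises the C3 ester and base transacylates; oxidative cleavage of an electron-rich benzyl ether meets it.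

19 to 16 and 17. The bond cut is the ester C(=O)–O bond at C3. The angelate is the most fragile group and is therefore introduced last among the skeletal pieces. The gain is the separation of the commercial acid 17 from the core. The demand is acylation of a hindered secondary benzylic alcohol without Z to E isomerisation and without elimination across C2–C3.

16 to 15. The bond cut is the acetate C–O bond at the primary oxygen. The two alcohols of 15 differ clearly in hindrance, so they can be told apart kinetically. The gain is that 15 carries no ester, which is what allows a basic ring closure before it. The demand is primary-over-secondary selectivity.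

15 to 12. The bond cut is O1–C7a, the aryl ether bond of ring B. It lies para to the acetyl group, and cutting it leaves both stereocentres in an open-chain syn diol that an allyl-metal addition can deliver. The gain is the loss of ring B and a precursor made of an arene and a four-carbon chain. The demand is a fluorine at C7a, a masked phenol, and a closure in which only the C2 oxygen can react.

12 to 11. The bonds cut are two acetal C–O bonds (protecting groups) at the C2 oxygen and the primary oxygen. They arise because the C–C bond formation delivers the C2 oxygen as an ether. The demand shapes the design: the ethers must come off without cleaving the aryl benzyl-type ether, without closing a cyclic acetal onto the neighbouring hydroxyl and without ionising the benzylic alcohol. A cyclic mixed acetal removable by a weak acid in an alcohol solvent is used for this reason in place of an alkoxymethyl ether.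

11 to 4 and 6. The bond cut is C1–C2 of the side chain (C3–C2 of the target), the only C–C bond between the aromatic half and the four-carbon unit; both stereocentres are made with it. The gain is two achiral pieces. The demand is an allyl-metal reagent with its oxygen cis to the metal-bearing carbon (for the syn relationship), reagent control of the absolute sense, and reaction at the aldehyde in the presence of the methyl ketone.

6 to 5. The bonds cut are the two acetal C–O bonds; the demand is only a mild acid catalyst.

4 to 3. The bond cut is the aryl C–CHO bond. The bromide is the handle left by electrophilic substitution. The demand is a formylation that tolerates a free methyl ketone, which excludes halogen–metal exchange and points to a palladium-catalysed carbonylation.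

3 to 2 to 1. The bonds cut are the ether O–CH2 bond and the C–Br bond. Bromination para to the phenol places the handle at the carbon that becomes C3a, with fluorine ortho to it and para to the acetyl group, exactly as the ring closure requires. The demand is para regioselectivity and O-alkylation faster than any attack on the aryl fluoride.

## Other disconnections considered

Alternative 1: The cut runs through ring A at C3a–C4 and C5–C6, so that the benzene ring is made last on a finished, stereodefined ring B. Diene A2, a cis-2,3-disubstituted 2,3-dihydrofuran whose C5 carries a ketene bis(trimethylsilyl) acetal vinyl group, would add to ynone A3 in a Diels–Alder reaction. The electron-rich terminus that becomes C3a should bond to the unsubstituted alkyne carbon, and loss of a silanol from the cyclohexadiene would aromatise ring A to A1.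
- In favour: two C–C bonds, the acetyl group and the C6 oxygen arrive in one convergent step with polarity-dictated regiochemistry. No halogenated arene is needed. The C6 oxygen emerges as a labile silyl ether, so the late oxidative unmasking of 19 is avoided. On these points it is the better plan.
- Against: A2 holds an allylic silyloxy group on an enol ether, so elimination across C2–C3 to a furan is an obvious escape under heat or Lewis acid, and it would destroy both stereocentres. A2 is moisture-sensitive. The two stereocentres still need their own asymmetric synthesis.
- Comparison: structurally both plans end with the same problem of differentiating three oxygens (equal). Mechanistically the cycloaddition is as predictable in regiochemistry as the closure 12 to 15, but it places C3 beside a developing aromatic system, whereas the chosen closure leaves both centres as spectators. In step economy A2 alone is estimated at seven to nine steps, so the sequence would be clearly longer than ten.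

Alternative 2: The cut is the C2–C1' bond, with O3 and C1' tied temporarily in a lactone. The dirhodium carbene from diazo ester A5, made from a (3R)-2,3-dihydrobenzofuran-3-ol, would insert into the C2–H bond activated by O1 and give the necessarily cis-fused γ-lactone A4. Horner–Wadsworth–Emmons methylenation would give α-methylene lactone A6, and hydride reduction the side-chain diol.
- In favour: only C3 needs absolute control, and the cis relationship is guaranteed by ring fusion instead of by reagent geometry; on diastereocontrol this is the better plan. Insertion next to an ether oxygen is well established, and the phosphonate serves twice.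
- Against: the acetyl group cannot be on board, because it would trap the carbene and would not survive lactone reduction. Hence the bromide placeholder in A5 and extra steps to convert it later. A 3-acyloxy dihydrobenzofuran is again poised to eliminate, cyclopropanation of electron-rich ring A may compete, and a diazo compound must be handled.
- Comparison: it is equal on the later primary/secondary differentiation, since reduction of A6 gives the diol pattern of 15. It is more secure in relative configuration. It is inferior in step economy (about thirteen or fourteen steps against ten) and in tolerance of the ketone that the chosen plan uses as its activating group.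

Alternative 3: The cut is C3–C3a. Conjugate addition of the non-chelated hydroxyl of A10 to menthyloxy butenolide A9, trans to the auxiliary, would give acetal A8. A Lewis acid would ionise the menthyloxy acetal to an oxocarbenium ion at the future C3, and the ring carbon ortho to the ether oxygen and para to the phenol would capture it, closing ring B as cis-fused lactone A7.
- In favour: two steps from cheap materials reach the whole bicyclic core. The chirality comes from a recoverable chiral-pool auxiliary. Acetyl and phenol are carried unprotected. In speed of access to the core and in protecting-group economy this is the better plan, and the cis fusion is enforced.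
- Against: the cation is poorly stabilised by its acyloxy oxygen and the arene is deactivated by the acetyl group, so a strong Lewis acid is needed. Under it the β-aryloxy lactone can fragment by retro-conjugate addition and lose the C2 configuration. A second ortho position, between the two oxygens, competes. From A7, α-methylenation and lactone reduction must be run beside a free phenol and an aryl ketone, which then need protection.
- Comparison: the stereo-determining oxa-conjugate addition is reversible, whereas the allylboration leading to 11 is irreversible. Once protection is added, the step count would end near that of the chosen plan, with more risk concentrated in the closure and the endgame.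

Key step: step 7

Remarks on the chemistry:
- Stereochemical check: the syn (1R,2R) triol 12 and the cis (2R,3R) ring of 15 and 20 describe the same spatial arrangement, so no structure needs correcting. The allylborane that gives the syn diol has its enol-ether oxygen cis to the CH2B carbon. In this 2-(alkoxymethyl) series that is formally the E isomer (CH2O outranks CH2B), although it corresponds to the "(Z)-γ-alkoxyallyl" reagent of the unsubstituted series.
- Assumption: the oxanyl (tetrahydropyranyl) acetal carbons are formed without control, so 6 to 11 are mixtures of epimers at these centres only, which converge in step 6.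
- Compound 2 can also be purchased; if it is, step 1 falls away.

## Route

Step 1
Reactants: 1 4'-fluoro-2'-hydroxyacetophenone
Product: 2 5'-bromo-4'-fluoro-2'-hydroxyacetophenone
Conditions: NBS (1.0 equiv), MeCN, 0 °C to rt
Reagents that add atoms: N-bromosuccinimide, O=C1CCC(=O)N1Br
Why: Electrophilic aromatic bromination; the phenol directs para, to the carbon that is also ortho to fluorine and meta to the acetyl group, while the position between OH and F is more hindered, and one equivalent of NBS limits double and side-chain bromination.

Step 2
Reactants: 2 5'-bromo-4'-fluoro-2'-hydroxyacetophenone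
Product: 3 1-{5-bromo-4-fluoro-2-[(4-methoxybenzyl)oxy]phenyl}ethanone
Conditions: 4-methoxybenzyl chloride (1.1 equiv), K2CO3, Bu4NI (cat.), DMF, rt to 40 °C
Reagents that add atoms: 4-methoxybenzyl chloride, COc1ccc(CCl)cc1
Why: Williamson ether synthesis on the chelated phenol; the benzylic chloride is far more electrophilic than the aryl fluoride, so O-alkylation should outrun intermolecular substitution of fluorine at this temperature.

Step 3
Reactants: 3 1-{5-bromo-4-fluoro-2-[(4-methoxybenzyl)oxy]phenyl}ethanone
Product: 4 5-acetyl-2-fluoro-4-[(4-methoxybenzyl)oxy]benzaldehyde
Conditions: Pd(OAc)2 (1 mol%), di(1-adamantyl)-n-butylphosphine (3 mol%), TMEDA (1.0 equiv), CO/H2 (1:1, 5 bar), toluene, 100 °C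
Reagents that add atoms: carbon monoxide, [C-]#[O+]
Why: Palladium-catalysed reductive carbonylation (formylation) of an aryl bromide by oxidative addition, CO insertion and hydrogenolysis of the acylpalladium bromide; unlike halogen–metal exchange it leaves the methyl ketone, the aryl fluoride and the benzyl-type ether untouched.

Step 4
Reactants: 5 2-methylenepropane-1,3-diol
Product: 6 2,2'-[(2-methylidenepropane-1,3-diyl)bis(oxy)]bis(oxane) (the bis-tetrahydropyranyl ether)
Conditions: 3,4-dihydro-2H-pyran (2.5 equiv), PPTS (5 mol%), CH2Cl2, rt
Reagents that add atoms: 3,4-dihydro-2H-pyran, C1=COCCC1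
Why: Acid-catalysed addition of both hydroxyls to the enol ether (tetrahydropyranylation); the acetal tolerates sec-BuLi and can later be removed with a pyridinium acid that spares the aryl 4-methoxybenzyl ether.

Step 5
Reactants: 4 5-acetyl-2-fluoro-4-[(4-methoxybenzyl)oxy]benzaldehyde; 6 bis-tetrahydropyranyl ether of 2-methylenepropane-1,3-diol
Product: 11 1-{4-fluoro-5-[(1R,2R)-1-hydroxy-2-(oxan-2-yloxy)-3-[(oxan-2-yloxy)methyl]but-3-en-1-yl]-2-[(4-methoxybenzyl)oxy]phenyl}ethanone (syn adduct; epimers at the oxanyl acetal carbons), via alkoxyallyllithium 7 (not isolated), via lithium methoxyborate 8 (not isolated), via alkoxyallylborane 9 (not isolated), via borinate ester 10 (not isolated)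
Conditions: 6 (1.6 equiv), sec-BuLi (1.5 equiv), THF, −78 °C; (−)-Ipc2BOMe [from (+)-α-pinene] (1.6 equiv), −78 °C; BF3·OEt2 (2.1 equiv), −78 °C; then 4 (1.0 equiv), −78 °C, 4 h; NaBO3·4H2O, THF/H2O, rt
Reagents that add atoms: none
Why: Brown alkoxyallylboration: allylic deprotonation gives the oxygen-chelated allyllithium 7, boron trapping and BF3 release allylborane 9 with the ether oxygen cis to CH2B, and 9 adds to the aldehyde through a chair Zimmerman–Traxler transition state in which that geometry places the oxygen axial and gives the syn relationship. The isopinocampheyl groups derived from (+)-α-pinene direct the allyl unit to the Si face of the aldehyde, which sets C1 as R and hence C2 as R. At −78 °C the aldehyde reacts far faster than the aryl methyl ketone, and the mildly basic perborate work-up releases the alcohol from borinate 10 without endangering ketone or aryl fluoride.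

Step 6
Reactants: 11 syn adduct with two tetrahydropyranyl ethers
Product: 12 (1R,2R)-1-{5-acetyl-2-fluoro-4-[(4-methoxybenzyl)oxy]phenyl}-3-methylidenebutane-1,2,4-triol
Conditions: PPTS (0.2 equiv), EtOH, 50 °C
Reagents that add atoms: none
Why: Transacetalisation of both tetrahydropyranyl ethers to ethanol under pyridinium catalysis; the oxocarbenium ion is trapped by the solvent, so no cyclic acetal forms with the neighbouring hydroxyl, and the acidity is too low to cleave the aryl 4-methoxybenzyl ether or to ionise the benzylic alcohol.

Step 7
Reactants: 12 (1R,2R)-1-{5-acetyl-2-fluoro-4-[(4-methoxybenzyl)oxy]phenyl}-3-methylidenebutane-1,2,4-triol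
Product: 15 1-{(2R,3R)-3-hydroxy-2-(3-hydroxyprop-1-en-2-yl)-6-[(4-methoxybenzyl)oxy]-2,3-dihydro-1-benzofuran-5-yl}ethanone (cis), via cesium alkoxide 13 (not isolated), via Meisenheimer adduct 14 (not isolated)
Conditions: Cs2CO3 (2.5 equiv), DMSO (0.02 M), 50 °C
Reagents that add atoms: none
Why: Cs2CO3 reversibly deprotonates the hydroxyls of 12; the C2 alkoxide 13 adds to C7a ipso to fluorine to give Meisenheimer adduct 14, whose charge is spread over C7, C3a and C5 and from C5 onto the acetyl oxygen, and loss of fluoride restores ring A and completes the O1–C7a bond. The closest known reaction type is the intramolecular SNAr etherification of fluoroarenes activated by a para acyl group (addition–elimination). Ring B closes by 5-exo attack, the electron pair moving into the π system of ring A outside the new five-membered ring. No stereocentre is created and no bond to C1 or C2 of the triol is broken, so the syn (1R,2R) arrangement should pass unchanged into the cis (2R,3R) ring. The step needs chemoselectivity among three hydroxyls, and ring size secures it: the benzylic alkoxide could only close a four-membered ring and the primary alkoxide a seven-membered one, while high dilution disfavours intermolecular O-arylation. The 4-methoxybenzyl ether is essential, because a free phenol would be deprotonated first and the phenoxide would cancel the activation by the acetyl group. The mild carbonate base keeps the concentration of ketone enolate low and so limits aldol side reactions.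

Step 8
Reactants: 15 cis-dihydrobenzofuran diol
Product: 16 2-{(2R,3R)-5-acetyl-3-hydroxy-6-[(4-methoxybenzyl)oxy]-2,3-dihydro-1-benzofuran-2-yl}prop-2-en-1-yl acetate
Conditions: AcCl (1.1 equiv), 2,4,6-collidine, CH2Cl2, −78 °C
Reagents that add atoms: acetyl chloride, CC(Cl)=O
Why: Kinetically selective O-acylation; acetyl chloride with the hindered base collidine at low temperature should acylate the unhindered primary allylic hydroxyl much faster than the secondary benzylic one, which is shielded by the cis substituent at C2.

Step 9
Reactants: 16 primary acetate with free C3 hydroxyl; 17 angelic acid [(Z)-2-methylbut-2-enoic acid]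
Product: 19 (2R,3R)-2-[3-(acetyloxy)prop-1-en-2-yl]-5-acetyl-6-[(4-methoxybenzyl)oxy]-2,3-dihydro-1-benzofuran-3-yl (2Z)-2-methylbut-2-enoate, via mixed anhydride 18 (not isolated)
Conditions: 17 (3 equiv), 2,4,6-trichlorobenzoyl chloride (3 equiv), Et3N (3 equiv), toluene, rt, 2 h; then 16, toluene, 80 °C (no DMAP)
Reagents that add atoms: none
Why: Yamaguchi-type esterification through the 2,4,6-trichlorobenzoyl mixed anhydride; the alcohol attacks the less hindered angeloyl carbonyl, and omitting the nucleophilic pyridine catalyst avoids the conjugate addition–elimination that isomerises angelates to the E esters.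

Step 10
Reactants: 19 4-methoxybenzyl ether of the target
Product: 20 (2R,3R)-2-[3-(acetyloxy)prop-1-en-2-yl]-5-acetyl-6-hydroxy-2,3-dihydro-1-benzofuran-3-yl (2Z)-2-methylbut-2-enoate (CNP0323250.1)
Conditions: DDQ (1.5 equiv), CH2Cl2/pH 7 phosphate buffer (10:1), 0 °C to rt
Reagents that add atoms: none
Why: Oxidative cleavage of the 4-methoxybenzyl ether: hydride abstraction by DDQ from the anisyl CH2 and hydrolysis of the resulting oxocarbenium ion to the phenol and 4-methoxybenzaldehyde; the buffered, non-nucleophilic medium should leave the benzylic angelate, the allylic acetate and both stereocentres alone.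

## Compound list

1 | 4'-fluoro-2'-hydroxyacetophenone | CC(=O)c1ccc(F)cc1O | starting material
2 | 5'-bromo-4'-fluoro-2'-hydroxyacetophenone | CC(=O)c1cc(Br)c(F)cc1O | intermediate
3 | 1-{5-bromo-4-fluoro-2-[(4-methoxybenzyl)oxy]phenyl}ethanone | CC(=O)c1cc(Br)c(F)cc1OCc1ccc(OC)cc1 | intermediate
4 | 5-acetyl-2-fluoro-4-[(4-methoxybenzyl)oxy]benzaldehyde | CC(=O)c1cc(C=O)c(F)cc1OCc1ccc(OC)cc1 | intermediate
5 | 2-methylenepropane-1,3-diol | C=C(CO)CO | starting material
6 | 2,2'-[(2-methylidenepropane-1,3-diyl)bis(oxy)]bis(oxane) | C=C(COC1CCCCO1)COC1CCCCO1 | intermediate
7 | {3-(oxan-2-yloxy)-2-[(oxan-2-yloxy)methyl]prop-2-en-1-yl}lithium, ether oxygen cis to CH2Li | [Li]C/C(COC1CCCCO1)=C\OC1CCCCO1 | intermediate (not isolated)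
8 | lithium B-methoxy-B-{3-(oxan-2-yloxy)-2-[(oxan-2-yloxy)methyl]prop-2-en-1-yl}diisopinocampheylborate, isopinocampheyl groups from (+)-α-pinene | [Li+].CO[B-](C/C(COC1CCCCO1)=C\OC1CCCCO1)([C@@H]1C[C@@H]2C[C@@H](C2(C)C)[C@H]1C)[C@@H]1C[C@@H]2C[C@@H](C2(C)C)[C@H]1C | intermediate (not isolated)
9 | B-{3-(oxan-2-yloxy)-2-[(oxan-2-yloxy)methyl]prop-2-en-1-yl}diisopinocampheylborane, ether oxygen cis to CH2B | B(C/C(COC1CCCCO1)=C\OC1CCCCO1)([C@@H]1C[C@@H]2C[C@@H](C2(C)C)[C@H]1C)[C@@H]1C[C@@H]2C[C@@H](C2(C)C)[C@H]1C | intermediate (not isolated)
10 | diisopinocampheylborinate ester of 11 (boron on the C1 oxygen) | C=C(COC1CCCCO1)[C@@H](OC1CCCCO1)[C@H](OB([C@@H]1C[C@@H]2C[C@@H](C2(C)C)[C@H]1C)[C@@H]1C[C@@H]2C[C@@H](C2(C)C)[C@H]1C)c1cc(C(C)=O)c(OCc2ccc(OC)cc2)cc1F | intermediate (not isolated)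
11 | 1-{4-fluoro-5-[(1R,2R)-1-hydroxy-2-(oxan-2-yloxy)-3-[(oxan-2-yloxy)methyl]but-3-en-1-yl]-2-[(4-methoxybenzyl)oxy]phenyl}ethanone | C=C(COC1CCCCO1)[C@@H](OC1CCCCO1)[C@H](O)c1cc(C(C)=O)c(OCc2ccc(OC)cc2)cc1F | intermediate
12 | (1R,2R)-1-{5-acetyl-2-fluoro-4-[(4-methoxybenzyl)oxy]phenyl}-3-methylidenebutane-1,2,4-triol | C=C(CO)[C@@H](O)[C@H](O)c1cc(C(C)=O)c(OCc2ccc(OC)cc2)cc1F | intermediate
13 | cesium C2-alkoxide of 12 | C=C(CO)[C@@H]([O-])[C@H](O)c1cc(C(C)=O)c(OCc2ccc(OC)cc2)cc1F.[Cs+] | intermediate (not isolated)
14 | cesium salt of the Meisenheimer adduct (C7a bearing O1 and F, charge on the acetyl oxygen) | C=C(CO)[C@H]1OC2(F)C=C(OCc3ccc(OC)cc3)C(=C(C)[O-])C=C2[C@H]1O.[Cs+] | intermediate (not isolated)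
15 | 1-{(2R,3R)-3-hydroxy-2-(3-hydroxyprop-1-en-2-yl)-6-[(4-methoxybenzyl)oxy]-2,3-dihydro-1-benzofuran-5-yl}ethanone | C=C(CO)[C@H]1Oc2cc(OCc3ccc(OC)cc3)c(C(C)=O)cc2[C@H]1O | intermediate
16 | 2-{(2R,3R)-5-acetyl-3-hydroxy-6-[(4-methoxybenzyl)oxy]-2,3-dihydro-1-benzofuran-2-yl}prop-2-en-1-yl acetate | C=C(COC(C)=O)[C@H]1Oc2cc(OCc3ccc(OC)cc3)c(C(C)=O)cc2[C@H]1O | intermediate
17 | angelic acid, (Z)-2-methylbut-2-enoic acid | C/C=C(/C)C(=O)O | starting material
18 | (Z)-2-methylbut-2-enoic 2,4,6-trichlorobenzoic anhydride | C/C=C(/C)C(=O)OC(=O)c1c(Cl)cc(Cl)cc1Cl | intermediate (not isolated)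
19 | (2R,3R)-2-[3-(acetyloxy)prop-1-en-2-yl]-5-acetyl-6-[(4-methoxybenzyl)oxy]-2,3-dihydro-1-benzofuran-3-yl (2Z)-2-methylbut-2-enoate | C=C(COC(C)=O)[C@H]1Oc2cc(OCc3ccc(OC)cc3)c(C(C)=O)cc2[C@H]1OC(=O)/C(C)=C\C | intermediate
20 | (2R,3R)-2-[3-(acetyloxy)prop-1-en-2-yl]-5-acetyl-6-hydroxy-2,3-dihydro-1-benzofuran-3-yl (2Z)-2-methylbut-2-enoate | C=C(COC(C)=O)[C@H]1Oc2cc(O)c(C(C)=O)cc2[C@H]1OC(=O)/C(C)=C\C | target

## Step count and least certain steps

Total: 10 steps. Longest linear sequence: 9 steps (steps 1, 2, 3, 5, 6, 7, 8, 9, 10, from 1 to 20); step 4 is a one-step branch from 5.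

Step 7 (key step). The addition–elimination may be slow, because the ether oxygen ortho to the acetyl group weakens the activation. Forcing it with stronger base or heat would let enolisation and aldol self-condensation of the methyl ketone, or intermolecular O-arylation by the primary hydroxyl, compete with ring closure. The fallback removes the Brønsted base altogether and sets out from 12. Persilylation (Me3SiCl, imidazole, DMF) would give the tris(trimethylsilyl) ether of 12, F3. A catalytic amount of CsF in DMF would unmask the alkoxides by attack of fluoride on silicon, and the C2 alkoxide should close ring B with release of fluoride, which carries the chain, to give the bis(trimethylsilyl) ether of 15, F4. Citric acid in MeOH on work-up would remove the remaining silyl groups, and the route is rejoined at 15.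

Step 5. Three things may go wrong:
- Loss of geometric purity of the allyl anion, because the ether oxygen of the 2-substituent can compete for lithium; this would erode the syn selectivity.
- Partial loss of an acetal under BF3.
- Weaker facial control than in the unsubstituted series.

The fallback changes from reagent control to catalyst control and sets out from 6. Lithiation as before and trapping with 2-isopropoxy-4,4,5,5-tetramethyl-1,3,2-dioxaborolane would give the isolable pinacol boronate F2, whose geometry can be checked and which can be purified. F2 and 4 would then be combined in toluene at −30 °C with a catalytic amount of (S)-TRIP, the 3,3'-bis(2,4,6-triisopropylphenyl)-1,1'-binaphthyl-2,2'-diyl hydrogen phosphate, in a chiral phosphoric acid-catalysed allylboration. This enantiomer is chosen on the expectation, by analogy with the parent allylation of benzaldehyde, that it directs addition to the Si face; the other enantiomer would be taken if the sense were the opposite. No BF3 is involved, and the route is rejoined at 11.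

Step 3. Hydrodebromination, by hydrogenolysis of the arylpalladium bromide before CO insertion, or slow turnover with this ortho-fluoro, para-alkoxy bromide may lower the conversion to aldehyde. The fallback sets out from 3. A Suzuki–Miyaura vinylation (potassium vinyltrifluoroborate, PdCl2(dppf), Et3N, n-PrOH, 90 °C) would give 1-{5-ethenyl-4-fluoro-2-[(4-methoxybenzyl)oxy]phenyl}ethanone F1. Lemieux–Johnson cleavage (K2OsO4·2H2O cat., NaIO4, 2,6-lutidine, dioxane/H2O, rt) would then give the aldehyde, and the route is rejoined at 4.

Step 9. Acylation of the hindered cis C3 hydroxyl may be sluggish. Prolonged heating would invite Z to E isomerisation of the angeloyl unit and elimination across C2–C3 with aromatisation of ring B. The fallback builds the Z alkene on the ester at low temperature and sets out from 16. Esterification with 2-[bis(2,2,2-trifluoroethoxy)phosphoryl]propanoic acid (DCC, DMAP cat., CH2Cl2, 0 °C to rt; no isomerisable alkene is present yet) would give the phosphonate ester F5. A Still–Gennari olefination with acetaldehyde (KN(SiMe3)2, 18-crown-6, THF, −78 °C) should then deliver the (Z)-2-methylbut-2-enoate, and the route is rejoined at 19.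

Step 10. Cleavage may be slow, because the aryloxy oxygen is conjugated with the acetyl group. With excess oxidant, hydride abstraction at C3–H or C2–H of the alkoxy-substituted dihydrobenzofuran could start and lead to aromatisation of ring B. The fallback replaces oxidation by chelation-assisted Lewis acid dealkylation and sets out from 19. MgBr2·OEt2 and Me2S in CH2Cl2 at 0 °C to rt should bind between the acetyl oxygen and the neighbouring ether oxygen, activate only that ether, and transfer the benzyl group to the sulfide. The route is rejoined at 20 without a new isolated compound.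

## Further compounds

F1 | step 3 | 1-{5-ethenyl-4-fluoro-2-[(4-methoxybenzyl)oxy]phenyl}ethanone | CC(=O)c1cc(C=C)c(F)cc1OCc1ccc(OC)cc1
F2 | step 5 | 2-{3-(oxan-2-yloxy)-2-[(oxan-2-yloxy)methyl]prop-2-en-1-yl}-4,4,5,5-tetramethyl-1,3,2-dioxaborolane, ether oxygen cis to CH2B | CC1(C)OB(C/C(COC2CCCCO2)=C\OC2CCCCO2)OC1(C)C
F3 | step 7 | tris(trimethylsilyl) ether of 12 | C=C(CO[Si](C)(C)C)[C@@H](O[Si](C)(C)C)[C@H](O[Si](C)(C)C)c1cc(C(C)=O)c(OCc2ccc(OC)cc2)cc1F
F4 | step 7 | bis(trimethylsilyl) ether of 15 | C=C(CO[Si](C)(C)C)[C@H]1Oc2cc(OCc3ccc(OC)cc3)c(C(C)=O)cc2[C@H]1O[Si](C)(C)C
F5 | step 9 | (2R,3R)-2-[3-(acetyloxy)prop-1-en-2-yl]-5-acetyl-6-[(4-methoxybenzyl)oxy]-2,3-dihydro-1-benzofuran-3-yl 2-[bis(2,2,2-trifluoroethoxy)phosphoryl]propanoate | C=C(COC(C)=O)[C@H]1Oc2cc(OCc3ccc(OC)cc3)c(C(C)=O)cc2[C@H]1OC(=O)C(C)P(=O)(OCC(F)(F)F)OCC(F)(F)F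
F0 | step 10 | none | none
A1 | alternative 1 | cis-5-acetyl-3-(tert-butyldimethylsilyloxy)-2-[3-(tert-butyldimethylsilyloxy)prop-1-en-2-yl]-6-(trimethylsilyloxy)-2,3-dihydrobenzofuran | C=C(CO[Si](C)(C)C(C)(C)C)[C@H]1Oc2cc(O[Si](C)(C)C)c(C(C)=O)cc2[C@H]1O[Si](C)(C)C(C)(C)C
A2 | alternative 1 | cis-5-[2,2-bis(trimethylsilyloxy)ethenyl]-3-(tert-butyldimethylsilyloxy)-2-[3-(tert-butyldimethylsilyloxy)prop-1-en-2-yl]-2,3-dihydrofuran | C=C(CO[Si](C)(C)C(C)(C)C)[C@H]1OC(C=C(O[Si](C)(C)C)O[Si](C)(C)C)=C[C@H]1O[Si](C)(C)C(C)(C)C
A3 | alternative 1 | but-3-yn-2-one | CC(=O)C#C
A4 | alternative 2 | cis-fused α-(diethoxyphosphoryl) γ-lactone of 5-bromo-6-(triisopropylsilyloxy)-2,3-dihydrobenzofuran | C5(P(=O)(OCC)OCC)[C@H]1Oc2cc(O[Si](C(C)C)(C(C)C)C(C)C)c(Br)cc2[C@H]1OC5=O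
A5 | alternative 2 | (3R)-5-bromo-6-(triisopropylsilyloxy)-2,3-dihydro-1-benzofuran-3-yl 2-diazo-2-(diethoxyphosphoryl)acetate | [N-]=[N+]=C(C(=O)O[C@H]1COc2cc(O[Si](C(C)C)(C(C)C)C(C)C)c(Br)cc21)P(=O)(OCC)OCC
A6 | alternative 2 | cis-fused α-methylene γ-lactone of 5-bromo-6-(triisopropylsilyloxy)-2,3-dihydrobenzofuran | C=C1[C@H]2Oc3cc(O[Si](C(C)C)(C(C)C)C(C)C)c(Br)cc3[C@H]2OC1=O
A7 | alternative 3 | cis-fused γ-lactone of 5-acetyl-6-hydroxy-2,3-dihydrobenzofuran | C5[C@H]1Oc2cc(O)c(C(C)=O)cc2[C@H]1OC5=O
A8 | alternative 3 | trans-4-(4-acetyl-3-hydroxyphenoxy)-5-[(1R,2S,5R)-menthyloxy]dihydrofuran-2(3H)-one | O=C1C[C@@H](Oc2ccc(C(C)=O)c(O)c2)[C@H](O[C@@H]2C[C@H](C)CC[C@H]2C(C)C)O1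
A9 | alternative 3 | (5R)-5-[(1R,2S,5R)-menthyloxy]furan-2(5H)-one | O=C1C=C[C@H](O[C@@H]2C[C@H](C)CC[C@H]2C(C)C)O1
A10 | alternative 3 | 2',4'-dihydroxyacetophenone | CC(=O)c1ccc(O)cc1O
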